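**Plan**

1. Locants: ring A = C1–C5, C10 (C20 = methyl on C10); ring B = C5, C6, O, C7, C8, C9, C10; ring C = C8, C9, C11, C12, C13, C14; ring D = C8, C14, C13, C16, C15 (C17 = exocyclic CH2). α = side of C20, β = side of H5; exo = face of ring C turned away from the C15–C16 bridge.
2. Retrosynthesis: lactol O–H ← O-PMB; oxirane ← C9=C11; C15=O ← allylic CH2; then cut C12–C13 (ring C), C13=C16 (ring D), the two C8–CH2 bonds, O–C6 (ring B), C2–O, C9–C10 and C5–C6.
3. Enabling feature: C9 of ring C lies between the quaternary carbons C8 and C10, so a C9–C11–C12 allyl cation has no β-hydrogen to lose. The unit C13–C16=C17 of ring D is the product side of an allylsilane SE2′ reaction, so C12–C13 can be closed from a ring-D allylsilane.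
4. Forward order: ring A (conjugate addition–aldol on a cyclohexenone) → ring B (oxepane acetal) → ring D (spiro-cyclopentene from two enolate alkylations and metathesis) → ring C last, then oxidation-state adjustments.
5. Stereochemistry: C5 by catalyst control; C10 by anti trapping of the enolate; C1/C2 by β-face hydride delivery to a 1,2-dione in the rigid A/B bicycle; C6 by thermodynamic acetalisation; C8 by alkylation anti to C20; C13 by the bridging cyclisation; C9/C11 by exo-face epoxidation.

Key step: step 15

Assumption: the C6 configuration of the target is taken to be the thermodynamically preferred anomer of the oxepane acetal and lactol, so acetal exchange (step 4) and the free lactol (step 21) should settle there. Transient centres (carbinol C9 in 5–16, 25, 26; C2 in 12; C8 in 20; C15 in 30; the ozonide carbon in 7) are left undefined because both epimers converge.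

**Route**

Step 1
Reactants: 1 2,4,4-trimethylcyclohex-2-en-1-one; 2 vinylmagnesium bromide (CH2=CHMgBr); 3 3-[(tert-butyldimethylsilyl)oxy]propanal
Product: 5 (2R,3R)-2-[3-(tert-butyldimethylsilyloxy)-1-hydroxypropyl]-2,4,4-trimethyl-3-vinylcyclohexan-1-one (carbinol epimers), via bromomagnesium enolate 4 (not isolated)
Conditions: CuBr·SMe2 (5 mol%), 1-[2-(diphenylphosphino)ferrocenyl]ethyldicyclohexylphosphine (Josiphos, 6 mol%; whichever enantiomer delivers the 3R centre), t-BuOMe, −78 °C; then 3, −78 → −40 °C; aq. NH4Cl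
Reagents that add atoms: none
Why: Copper-catalysed asymmetric conjugate addition of the Grignard reagent should set C5 under ligand control, and aldol trapping of the magnesium enolate by 3 should occur anti to the new vinyl group, which gives the quaternary C10 trans to C5 (conjugate addition–aldol three-component coupling).

Step 2
Reactants: 5 aldol adduct
Product: 6 benzoate of 5 (benzoyloxy on the carbinol carbon C9)
Conditions: PhCOCl, DMAP (cat.), pyridine, CH2Cl2, 0 °C → rt
Reagents that add atoms: benzoyl chloride O=C(Cl)c1ccccc1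
Why: DMAP-catalysed acylation masks the carbinol as a base-stable ester without α-hydrogens, so that it can neither undergo retro-aldol cleavage nor form a five-membered lactol with C6 later on.

Step 3
Reactants: 6 benzoate
Product: 8 2-[1-(benzoyloxy)-3-(tert-butyldimethylsilyloxy)propyl]-2,6,6-trimethyl-3-oxocyclohexane-1-carbaldehyde (C6 aldehyde; C5/C10 trans as in 5), via ozonide 7 (not isolated)
Conditions: O3, CH2Cl2, −78 °C; then PPh3, −78 °C → rt
Reagents that add atoms: ozone [O-][O+]=O
Why: Ozonolysis with reductive work-up cleaves the only alkene and reveals C6 at the aldehyde oxidation level; no stereocentre is formed or touched.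

Step 4
Reactants: 8 keto aldehyde
Product: 10 trans-fused ring A/B keto acetal (6β-(4-methoxybenzyloxy)oxepane; C1 ketone; C9 benzoate), via oxepane lactol 9 (not isolated)
Conditions: HF·pyridine, THF, 0 °C; then 4-MeOC6H4CH2OH, PPTS (cat.), MgSO4, CH2Cl2, rt
Reagents that add atoms: 4-methoxybenzyl alcohol COc1ccc(CO)cc1
Why: Acidic fluoride desilylation (no acyl migration) frees the C7 hydroxyl, which closes ring B as the seven-membered lactol, and acid-catalysed acetal exchange should then give the thermodynamically preferred trans-fused anomer at C6 (acetalisation).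

Step 5
Reactants: 10 keto acetal
Product: 12 2-hydroxy-1-ketone (either C2 epimer), via lithium enolate 11 (not isolated)
Conditions: LiN(SiMe3)2, THF, −78 °C; then 2-(phenylsulfonyl)-3-phenyloxaziridine, −78 °C; aq. NH4Cl
Reagents that add atoms: 2-(phenylsulfonyl)-3-phenyloxaziridine O=S(=O)(N1OC1c1ccccc1)c1ccccc1
Why: C2 is the only enolisable position of the C1 ketone (C10 is quaternary), so electrophilic enolate hydroxylation with the N-sulfonyloxaziridine introduces the C2 oxygen regiospecifically; its configuration is erased in step 6.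

Step 6
Reactants: 12 hydroxy ketone
Product: 13 1,2-dione (in equilibrium with its C2 enol)
Conditions: DMP, NaHCO3, CH2Cl2, rt
Reagents that add atoms: none
Why: Periodinane oxidation of the α-hydroxy ketone gives the 1,2-dione, so that both ring-A carbinol centres can be set together by reduction.

Step 7
Reactants: 13 dione
Product: 14 1α,2α-diol
Conditions: NaBH4, CeCl3·7H2O, MeOH/CH2Cl2, −40 → 0 °C
Reagents that add atoms: none
Why: In the rigid trans-fused A/B chair the α-face of C1 and C2 is closed by the syn-axial methyl groups on C10 and C4, so both hydrides should arrive from the β-face (axial attack at C1, forced equatorial attack at C2) and give the cis-diol on the side of C20 (Luche reduction).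

Step 8
Reactants: 14 diol
Product: 15 1,2-O-(di-tert-butylsilylene) derivative
Conditions: t-Bu2Si(OSO2CF3)2, 2,6-lutidine, CH2Cl2, 0 °C
Reagents that add atoms: di-tert-butylsilyl bis(trifluoromethanesulfonate) CC(C)(C)[Si](OS(=O)(=O)C(F)(F)F)(OS(=O)(=O)C(F)(F)F)C(C)(C)C
Why: Cyclic silylene formation ties the cis-diol into one ring that is stable to enolates, Grignard reagents and the cationic key step, and is removable by fluoride without touching the acetal.

Step 9
Reactants: 15 silylene benzoate
Product: 16 C9 alcohol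
Conditions: i-Bu2AlH, CH2Cl2, −78 °C; aq. KNaC4H4O6
Reagents that add atoms: none
Why: Hydride reduction of the benzoate releases the C9 carbinol without the basic methanolysis that could open the five-membered silylene.

Step 10
Reactants: 16 alcohol
Product: 17 ring-B ketone (C9 ketone, C8 methylene)
Conditions: DMP, NaHCO3, CH2Cl2, rt
Reagents that add atoms: none
Why: Periodinane oxidation of the hindered secondary alcohol gives the C9 ketone, whose only enolisable position is C8.

Step 11
Reactants: 17 ring-B ketone; 18 allyl bromide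
Product: 20 8-allyl ketone (either C8 epimer), via lithium enolate 19 (not isolated)
Conditions: LiN(SiMe3)2, THF, −78 °C; then 18, DMPU, −78 → −40 °C
Reagents that add atoms: none
Why: Enolate alkylation introduces the first arm (future C14–C13); the lithium counter-ion and low temperature are chosen to keep β-elimination of the ring oxygen from the enolate slow.

Step 12
Reactants: 20 8-allyl ketone; 21 [2-(chloromethyl)allyl]trimethylsilane
Product: 23 8-allyl-8-[2-(trimethylsilylmethyl)allyl] ketone (quaternary C8), via lithium enolate 22 (not isolated)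
Conditions: LiN(SiMe3)2, THF/DMPU, −78 °C; then 21, Bu4NI (cat.), −78 → −20 °C
Reagents that add atoms: none
Why: Alkylation of the tetrasubstituted enolate creates the quaternary C8; the electrophile should approach anti to the axial C10 methyl, which shields the α-face of C8 across the enolate, so the silylated arm (future C15) ends up β and the allyl arm (future C14) α.

Step 13
Reactants: 23 dialkylated ketone
Product: 24 spiro-cyclopentene (rings A, B and D; allylsilane C13=C16–C17H2SiMe3)
Conditions: second-generation Grubbs catalyst (H2IMes)(PCy3)Cl2Ru=CHPh (5 mol%), CH2Cl2, 40 °C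
Reagents that add atoms: none
Why: Ring-closing olefin metathesis of the two arms closes the five-membered ring D with loss of ethylene and places the allylsilane needed for step 15; no stereocentre is created.

Step 14
Reactants: 24 spiro ketone; 2 vinylmagnesium bromide (CH2=CHMgBr)
Product: 25 9-vinyl-9-ol (tertiary allylic alcohol, either C9 epimer)
Conditions: LaCl3·2LiCl (0.3 equiv), THF, 0 °C → rt; aq. NH4Cl
Reagents that add atoms: none
Why: 1,2-Addition of the Grignard reagent is the only pathway open to the non-enolisable C9 ketone and brings in C11 and C12; the C9 configuration is irrelevant because C9 becomes trigonal in step 15.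

Step 15
Reactants: 25 tertiary allylic alcohol
Product: 27 tetracyclic diene (rings A–D; C9=C11 and C16=C17), via trifluoroacetate 26 (not isolated)
Conditions: (CF3CO)2O, 2,6-lutidine, CH2Cl2, −78 °C; then (CF3)2CHOH, −78 → −20 °C
Reagents that add atoms: none
Why: Trifluoroacetylation gives 26, whose C9–O bond should ionise under buffered, non-acidic solvolytic conditions to the C9–C11–C12 allyl cation; since C9 sits between the quaternary C8 and C10 the cation has no β-hydrogen to lose, so it is captured at its primary terminus C12 by the γ-carbon C13 of the ring-D allylsilane, and loss of silicon from the β-silyl cation at C16 gives the C16=C17 methylene regiospecifically. The closest known reaction type is the allylsilane-terminated cation–olefin cyclisation, that is, an intramolecular Hosomi–Sakurai allylation with an allylic cation as electrophile. Ring C closes in a six-membered mode that is exo with respect to the allylsilane double bond (C16 stays outside the new ring) and takes all three allyl-cation carbons into the ring, which leaves C9=C11 endocyclic. The only new stereocentre, C13, is controlled by the spiro centre C8: the C9-bound cation can reach C13 only on the face of ring D that carries C9, so the bridgehead configuration of the bicyclo[3.2.1]octane follows from C8. The step needs chemoselective ionisation of the allylic ester in the presence of the C6 acetal and bond formation C12–C13 rather than C9–C13 or C12–C16; the first is secured by strain relief at the doubly neopentyl C9 and the absence of acid, the second by ring size (six against four) and the β-silicon effect.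

Step 16
Reactants: 27 silylene diene
Product: 28 1α,2α-diol
Conditions: HF·pyridine, pyridine, THF, 0 °C → rt
Reagents that add atoms: none
Why: Fluoride cleavage of the silylene (desilylation) is now safe because the allylsilane has been consumed, and buffered conditions leave the PMB acetal intact.

Step 17
Reactants: 28 diol
Product: 29 1α,2α-diacetate
Conditions: Ac2O, DMAP, pyridine, 40 °C
Reagents that add atoms: acetic anhydride CC(=O)OC(C)=O
Why: DMAP-catalysed acetylation installs both acetates of the target, the hindered axial C2 hydroxyl requiring the nucleophilic catalyst and gentle heating.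

Step 18
Reactants: 29 diacetate
Product: 30 15-ol (either C15 epimer)
Conditions: SeO2 (0.3 equiv), t-BuOOH, CH2Cl2, 0 °C → rt
Reagents that add atoms: selenium dioxide O=[Se]=O (catalytic oxygen carrier); tert-butyl hydroperoxide CC(C)(C)OO
Why: Allylic oxidation by selenium dioxide (ene reaction, then [2,3]-sigmatropic shift) should occur at C15, the only allylic CH2 of the 1,1-disubstituted alkene (C13 is a bridgehead), while C9=C11 is spared because the allylic carbons on its disubstituted end (C8, C10) carry no hydrogen.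

Step 19
Reactants: 30 allylic alcohol
Product: 31 15-oxo-16-ene (α-methylene cyclopentanone)
Conditions: DMP, NaHCO3, CH2Cl2, 0 °C → rt
Reagents that add atoms: none
Why: Periodinane oxidation of the allylic alcohol gives the enone of ring D and removes the undefined C15 centre.

Step 20
Reactants: 31 enone
Product: 32 9,11-exo-epoxide (PMB acetal of the target)
Conditions: 3-ClC6H4CO3H, NaHCO3, CH2Cl2, 0 °C
Reagents that add atoms: 3-chloroperoxybenzoic acid OOC(=O)c1cccc(Cl)c1
Why: Peracid epoxidation (Prilezhaev reaction) should select the electron-rich trisubstituted C9=C11 over the enone alkene and attack the exo face, because the endo face is covered by the C15–C16 bridge; this sets C9 and C11.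

Step 21
Reactants: 32 PMB acetal
Product: 33 target CNP0224512.1
Conditions: DDQ, CH2Cl2/pH 7 phosphate buffer, 0 °C → rt
Reagents that add atoms: none
Why: Oxidative cleavage of the p-methoxybenzyl acetal by DDQ releases the lactol under neutral conditions that the oxirane, the enone and the acetates tolerate; the lactol should settle at the preferred C6 anomer.

**Compound list**

1 | 2,4,4-trimethylcyclohex-2-en-1-one | CC1=CC(C)(C)CCC1=O | starting material
2 | vinylmagnesium bromide (CH2=CHMgBr) | C=C[Mg]Br | starting material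
3 | 3-[(tert-butyldimethylsilyl)oxy]propanal | O=CCCO[Si](C)(C)C(C)(C)C | starting material
4 | bromomagnesium (3R)-2,4,4-trimethyl-3-vinylcyclohex-1-en-1-olate | C=C[C@@H]1C(C)(C)CCC(O[Mg]Br)=C1C | intermediate
5 | (2R,3R)-2-[3-(tert-butyldimethylsilyloxy)-1-hydroxypropyl]-2,4,4-trimethyl-3-vinylcyclohexan-1-one (carbinol epimers) | C=C[C@@H]1C(C)(C)CCC(=O)[C@@]1(C)C(O)CCO[Si](C)(C)C(C)(C)C | intermediate
6 | benzoate of 5 | C=C[C@@H]1C(C)(C)CCC(=O)[C@@]1(C)C(OC(=O)c2ccccc2)CCO[Si](C)(C)C(C)(C)C | intermediate
7 | 1,2,4-trioxolane (ozonide) of 6 | O1OC(OC1)[C@@H]2C(C)(C)CCC(=O)[C@@]2(C)C(OC(=O)c3ccccc3)CCO[Si](C)(C)C(C)(C)C | intermediate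
8 | C6 aldehyde: 2-[1-(benzoyloxy)-3-(tert-butyldimethylsilyloxy)propyl]-2,6,6-trimethyl-3-oxocyclohexane-1-carbaldehyde, C5/C10 trans | O=C[C@@H]1C(C)(C)CCC(=O)[C@@]1(C)C(OC(=O)c2ccccc2)CCO[Si](C)(C)C(C)(C)C | intermediate
9 | trans-fused oxepane lactol (6-OH; C1 ketone; C9 benzoate) | C1CO[C@@H](O)[C@@H]2C(C)(C)CCC(=O)[C@@]2(C)C1OC(=O)c3ccccc3 | intermediate
10 | 6β-(4-methoxybenzyloxy)oxepane acetal, C1 ketone, C9 benzoate (rings A and B) | C1CO[C@@H](OCc4ccc(OC)cc4)[C@@H]2C(C)(C)CCC(=O)[C@@]2(C)C1OC(=O)c3ccccc3 | intermediate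
11 | lithium enolate of 10 (C1–OLi, C1=C2) | C1CO[C@@H](OCc4ccc(OC)cc4)[C@@H]2C(C)(C)CC=C(O[Li])[C@@]2(C)C1OC(=O)c3ccccc3 | intermediate
12 | 2-hydroxy-1-ketone (C2 epimers) | C1CO[C@@H](OCc4ccc(OC)cc4)[C@@H]2C(C)(C)CC(O)C(=O)[C@@]2(C)C1OC(=O)c3ccccc3 | intermediate
13 | 1,2-dione | C1CO[C@@H](OCc4ccc(OC)cc4)[C@@H]2C(C)(C)CC(=O)C(=O)[C@@]2(C)C1OC(=O)c3ccccc3 | intermediate
14 | 1α,2α-diol | C1CO[C@@H](OCc4ccc(OC)cc4)[C@@H]2C(C)(C)C[C@H](O)[C@H](O)[C@@]2(C)C1OC(=O)c3ccccc3 | intermediate
15 | 1α,2α-O-(di-tert-butylsilylene) C9 benzoate | C1CO[C@@H](OCc4ccc(OC)cc4)[C@@H]2C(C)(C)C[C@H](O[Si]5(C(C)(C)C)C(C)(C)C)[C@H](O5)[C@@]2(C)C1OC(=O)c3ccccc3 | intermediate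
16 | C9 alcohol | C1CO[C@@H](OCc4ccc(OC)cc4)[C@@H]2C(C)(C)C[C@H](O[Si]5(C(C)(C)C)C(C)(C)C)[C@H](O5)[C@@]2(C)C1O | intermediate
17 | ring-B ketone (C9=O, C8H2) | C1CO[C@@H](OCc4ccc(OC)cc4)[C@@H]2C(C)(C)C[C@H](O[Si]5(C(C)(C)C)C(C)(C)C)[C@H](O5)[C@@]2(C)C1=O | intermediate
18 | allyl bromide | C=CCBr | starting material
19 | lithium enolate of 17 (C9–OLi, C8=C9) | [Li]OC1=CCO[C@@H](OCc4ccc(OC)cc4)[C@@H]2C(C)(C)C[C@H](O[Si]5(C(C)(C)C)C(C)(C)C)[C@H](O5)[C@@]12C | intermediate
20 | 8-allyl ketone (C8 epimers) | C=CCC1CO[C@@H](OCc4ccc(OC)cc4)[C@@H]2C(C)(C)C[C@H](O[Si]5(C(C)(C)C)C(C)(C)C)[C@H](O5)[C@@]2(C)C1=O | intermediate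
21 | [2-(chloromethyl)allyl]trimethylsilane | C=C(CCl)C[Si](C)(C)C | starting material
22 | lithium enolate of 20 | [Li]OC1=C(CC=C)CO[C@@H](OCc4ccc(OC)cc4)[C@@H]2C(C)(C)C[C@H](O[Si]5(C(C)(C)C)C(C)(C)C)[C@H](O5)[C@@]12C | intermediate
23 | 8-allyl-8-[2-(trimethylsilylmethyl)allyl] ketone (allyl α, silylated arm β) | C=CC[C@]1(CC(=C)C[Si](C)(C)C)CO[C@@H](OCc4ccc(OC)cc4)[C@@H]2C(C)(C)C[C@H](O[Si]5(C(C)(C)C)C(C)(C)C)[C@H](O5)[C@@]2(C)C1=O | intermediate
24 | spiro-cyclopentene ketone (rings A, B, D; C13=C16 bearing CH2SiMe3) | C[Si](C)(C)CC1=CC[C@]2(C1)CO[C@@H](OCc4ccc(OC)cc4)[C@@H]3C(C)(C)C[C@H](O[Si]5(C(C)(C)C)C(C)(C)C)[C@H](O5)[C@@]3(C)C2=O | intermediate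
25 | 9-vinyl-9-ol (C9 epimers) | C[Si](C)(C)CC1=CC[C@]2(C1)CO[C@@H](OCc4ccc(OC)cc4)[C@@H]3C(C)(C)C[C@H](O[Si]5(C(C)(C)C)C(C)(C)C)[C@H](O5)[C@@]3(C)C2(O)C=C | intermediate
26 | 9-trifluoroacetate of 25 | C[Si](C)(C)CC1=CC[C@]2(C1)CO[C@@H](OCc4ccc(OC)cc4)[C@@H]3C(C)(C)C[C@H](O[Si]5(C(C)(C)C)C(C)(C)C)[C@H](O5)[C@@]3(C)C2(OC(=O)C(F)(F)F)C=C | intermediate
27 | tetracyclic 9(11),16-diene, silylene, PMB acetal | C=C1C[C@@]23CO[C@@H](OCc4ccc(OC)cc4)[C@@H]5C(C)(C)C[C@H](O[Si]6(C(C)(C)C)C(C)(C)C)[C@H](O6)[C@@]5(C)C2=CC[C@@H]1C3 | intermediate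
28 | 1α,2α-diol diene | C=C1C[C@@]23CO[C@@H](OCc4ccc(OC)cc4)[C@@H]5C(C)(C)C[C@H](O)[C@H](O)[C@@]5(C)C2=CC[C@@H]1C3 | intermediate
29 | 1α,2α-diacetate diene | C=C1C[C@@]23CO[C@@H](OCc4ccc(OC)cc4)[C@@H]5C(C)(C)C[C@H](OC(C)=O)[C@H](OC(C)=O)[C@@]5(C)C2=CC[C@@H]1C3 | intermediate
30 | 15-hydroxy diene (C15 epimers) | C=C1C(O)[C@@]23CO[C@@H](OCc4ccc(OC)cc4)[C@@H]5C(C)(C)C[C@H](OC(C)=O)[C@H](OC(C)=O)[C@@]5(C)C2=CC[C@@H]1C3 | intermediate
31 | 15-oxo-9(11),16-diene | C=C1C(=O)[C@@]23CO[C@@H](OCc4ccc(OC)cc4)[C@@H]5C(C)(C)C[C@H](OC(C)=O)[C@H](OC(C)=O)[C@@]5(C)C2=CC[C@@H]1C3 | intermediate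
32 | 9,11-exo-epoxide, PMB acetal | C=C1C(=O)[C@@]23CO[C@@H](OCc4ccc(OC)cc4)[C@@H]5C(C)(C)C[C@H](OC(C)=O)[C@H](OC(C)=O)[C@@]5(C)[C@]26O[C@@H]6C[C@@H]1C3 | intermediate
33 | CNP0224512.1 | C=C1C(=O)[C@@]23CO[C@@H](O)[C@@H]4C(C)(C)C[C@H](OC(C)=O)[C@H](OC(C)=O)[C@@]4(C)[C@]24O[C@@H]4C[C@@H]1C3 | target

**Step count and risks**

Total step count: 21. Longest linear sequence: 21 steps (from 1).

Three steps most likely to fail:

Step 1. The copper-catalysed addition may be slow at the neopentyl β-carbon of the α-substituted enone and may give poor enantiofacial discrimination; the hindered aldolate may also revert. Fallback: setting out from 1, 2 and 3, the same conjugate addition–aldol coupling is run with CuBr·SMe2 and no chiral ligand. This should give 5 as a racemate, that is, together with its enantiomer (2S,3S)-2-[3-(tert-butyldimethylsilyloxy)-1-hydroxypropyl]-2,4,4-trimethyl-3-vinylcyclohexan-1-one F1. The enantiomers are separated by preparative chromatography on a chiral stationary phase, and the route is re-entered at 5.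

Step 12. The C8 enolate may expel the ring-B oxygen (β-elimination), and the facial discrimination of the second alkylation by the C10 methyl may be too weak. Fallback: setting out from 17, the silylated arm is introduced first (LiN(SiMe3)2, then 21) to give 8-[2-(trimethylsilylmethyl)allyl] ketone F2. Its potassium enolate (KN(SiMe3)2, −78 °C) is O-acylated at once with allyl chloroformate to allyl enol carbonate F3. Pd2(dba)3 with (S)-4-tert-butyl-2-[2-(diphenylphosphino)phenyl]-4,5-dihydrooxazole (or its enantiomer, whichever matches the substrate) then effects decarboxylative allylic alkylation (Tsuji allylation) under catalyst control. This delivers the allyl arm to the chosen face of a non-basic palladium enolate and comes back to the route at 23.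

Step 20. The peracid may attack the endo face of the hindered C9=C11 double bond. Fallback: setting out from 31, N-bromosuccinimide in aqueous 1,2-dimethoxyethane should form the bromonium ion on the face the peracid prefers, and water should open it at the tertiary C9 from the opposite face. This gives 9-hydroxy-11-bromide F4 (hydroxyl exo, bromine endo). Ag2O then closes the oxirane by intramolecular displacement with inversion at C11, which places the oxygen on the exo face and comes back to the route at 32.

**Further compounds**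

F1 | step 1 | (2S,3S)-2-[3-(tert-butyldimethylsilyloxy)-1-hydroxypropyl]-2,4,4-trimethyl-3-vinylcyclohexan-1-one (enantiomer of 5) | C=C[C@H]1C(C)(C)CCC(=O)[C@]1(C)C(O)CCO[Si](C)(C)C(C)(C)C
F2 | step 12 | 8-[2-(trimethylsilylmethyl)allyl] ketone (C8 epimers) | C=C(C[Si](C)(C)C)CC1CO[C@@H](OCc4ccc(OC)cc4)[C@@H]2C(C)(C)C[C@H](O[Si]5(C(C)(C)C)C(C)(C)C)[C@H](O5)[C@@]2(C)C1=O
F3 | step 12 | allyl enol carbonate of F2 (C8=C9–O–CO2-allyl) | C=CCOC(=O)OC1=C(CC(=C)C[Si](C)(C)C)CO[C@@H](OCc4ccc(OC)cc4)[C@@H]2C(C)(C)C[C@H](O[Si]5(C(C)(C)C)C(C)(C)C)[C@H](O5)[C@@]12C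
F4 | step 20 | 9-exo-hydroxy-11-endo-bromide of 31 | C=C1C(=O)[C@@]23CO[C@@H](OCc4ccc(OC)cc4)[C@@H]5C(C)(C)C[C@H](OC(C)=O)[C@H](OC(C)=O)[C@@]5(C)[C@@]2(O)[C@@H](Br)C[C@@H]1C3
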